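**Strategy.** The flavone is cut at the O1–C8a ether bond of ring C. Ring A carries its only hydrogen at C8, between C8a and the oxygenated C7. A bromine put there by simple electrophilic substitution can therefore act as the leaving group for a C8/C8a aryne, which the diketone enolate oxygen captures at C8a. In one operation this cine substitution closes the pyranone ring and returns hydrogen to C8. The precursor is an open-chain 1,3-diaryl-1,3-diketone whose ring-A aryl group bears bromine meta to the acyl carbon, with both future phenols masked as methoxymethyl ethers.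

Key step: step 6

Remark: ring positions are numbered as in the flavone (O1, C2, C3, C4, C4a, C5 to C8, C8a; ring B primed); compounds 9 to 11 are written as lithium species, and LiTMP (lithium 2,2,6,6-tetramethylpiperidide) is made in the flask from the amine and n-BuLi.

**Step 1**
Reactants: 1 1-(2,3,4-trihydroxyphenyl)ethanone (gallacetophenone); 2 chloromethyl methyl ether
Product: 3 1-[2,3-dihydroxy-4-(methoxymethoxy)phenyl]ethanone
Conditions: 2 (1.05 equiv), K2CO3 (1.1 equiv), acetone, 0 °C → rt, under argon
Reagents that add atoms: none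
Why: Williamson-type methoxymethylation of the most acidic phenol: O4–H is para to the acetyl group and not hydrogen-bonded, so with one equivalent of weak base and of reagent it should react ahead of O3–H and the chelated O2–H.

**Step 2**
Reactants: 3 1-[2,3-dihydroxy-4-(methoxymethoxy)phenyl]ethanone
Product: 4 1-[2,3-dimethoxy-4-(methoxymethoxy)phenyl]ethanone
Conditions: MeI (4 equiv), K2CO3 (4 equiv), DMF, 45 °C
Reagents that add atoms: iodomethane, CI
Why: Williamson ether synthesis; excess MeI and carbonate in DMF should also methylate the chelated O2–H, and the acetal is inert to base.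

**Step 3**
Reactants: 4 1-[2,3-dimethoxy-4-(methoxymethoxy)phenyl]ethanone
Product: 5 1-[5-bromo-2,3-dimethoxy-4-(methoxymethoxy)phenyl]ethanone
Conditions: NBS (1.05 equiv), MeCN, 0 °C → rt, dark
Reagents that add atoms: N-bromosuccinimide, O=C1CCC(=O)N1Br
Why: Electrophilic aromatic bromination; C5 is ortho to the acetal oxygen on C4, para to the C2 methoxy group and meta to the acetyl group, whereas C6 lies ortho to the carbonyl, and NBS releases no free acid, so the acetyl methyl group and the acetal should be spared.

**Step 4**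
Reactants: 6 methyl 3-hydroxy-4,5-dimethoxybenzoate; 2 chloromethyl methyl ether
Product: 7 methyl 3,4-dimethoxy-5-(methoxymethoxy)benzoate
Conditions: 2 (1.3 equiv), K2CO3 (2 equiv), acetone, rt
Reagents that add atoms: none
Why: Williamson-type methoxymethylation of the single phenol; the methyl ester is untouched by carbonate in acetone.

**Step 5**
Reactants: 5 1-[5-bromo-2,3-dimethoxy-4-(methoxymethoxy)phenyl]ethanone; 7 methyl 3,4-dimethoxy-5-(methoxymethoxy)benzoate
Product: 8 1-[5-bromo-2,3-dimethoxy-4-(methoxymethoxy)phenyl]-3-[3,4-dimethoxy-5-(methoxymethoxy)phenyl]propane-1,3-dione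
Conditions: NaH (3 equiv), THF, reflux; then aq. AcOH to pH 6, 0 °C
Reagents that add atoms: none
Why: Crossed Claisen condensation in which the sodium enolate of the methyl ketone is acylated by the non-enolisable benzoate and the product is held as its sodium diketonate; the aryl bromide and both acetals are inert to NaH.

**Step 6**
Reactants: 8 1-[5-bromo-2,3-dimethoxy-4-(methoxymethoxy)phenyl]-3-[3,4-dimethoxy-5-(methoxymethoxy)phenyl]propane-1,3-dione
Product: 12 2-[3,4-dimethoxy-5-(methoxymethoxy)phenyl]-5,6-dimethoxy-7-(methoxymethoxy)-4H-chromen-4-one, via lithium enolate of the bromo diketone 9 (not isolated), via aryne lithium enolate 10 (not isolated), via 8-lithio flavone 11 (not isolated)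
Conditions: LiTMP (4 equiv, from 2,2,6,6-tetramethylpiperidine and n-BuLi), THF (0.02 M, slow addition of 8), −78 → 0 °C; then aq. NH4Cl
Reagents that add atoms: none
Why: Proposed new method: LiTMP should first give lithium diketonate 9, then remove the lone ring-A hydrogen (on the future C8a, next to bromine) with loss of LiBr to give aryne 10, whose (Z)-enolate oxygen adds to the in-plane aryne orbital at C8a to give aryllithium 11, protonated at C8 by the amine formed in the flask. The closest known reaction types are amide-base aryne cyclisations of haloarenes carrying tethered N, O or enolate nucleophiles and the base-mediated SNAr closure of 1-(2-fluoroaryl)-1,3-diketones to flavones; capture of a base-generated aryne by a diketonate oxygen to form a pyranone has not been shown. Ring C closes in a six-membered exo-dig mode, C8 of the aryne staying outside the new ring, whereas attack at C8 would need a meta-bridged seven-membered ring and C-attack by the central carbon a four-membered ring. No stereocentre is created. The step needs cine substitution (bromide leaves C8, oxygen enters C8a), which is secured because bromine has a single ortho hydrogen, the tether reaches only C8a, and the C7 oxygen polarises the aryne so that the nucleophile adds at the distal carbon and the carbanion develops at C8 beside oxygen. LiTMP is preferred to a less hindered amide because it neither adds readily to arynes nor transfers hydride and is too weak to metalate the ring-B ethers, and high dilution favours the intramolecular capture.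

**Step 7**
Reactants: 12 2-[3,4-dimethoxy-5-(methoxymethoxy)phenyl]-5,6-dimethoxy-7-(methoxymethoxy)-4H-chromen-4-one
Product: 13 7-hydroxy-2-(3-hydroxy-4,5-dimethoxyphenyl)-5,6-dimethoxy-4H-chromen-4-one (7,5'-dihydroxy-5,6,3',4'-tetramethoxyflavone)
Conditions: HCl (3 M aq.), MeOH, 50 °C
Reagents that add atoms: none
Why: Acid-catalysed acetal cleavage (transacetalisation to dimethoxymethane) frees O7–H and O5'–H; aryl methyl ethers, including the C5 methoxy group peri to the carbonyl, need Lewis acids or HBr and should survive dilute HCl in methanol.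

**Compound list**
1 | 1-(2,3,4-trihydroxyphenyl)ethanone (gallacetophenone) | CC(=O)c1ccc(O)c(O)c1O | starting material
2 | chloromethyl methyl ether | COCCl | starting material
3 | 1-[2,3-dihydroxy-4-(methoxymethoxy)phenyl]ethanone | CC(=O)c1ccc(OCOC)c(O)c1O | intermediate
4 | 1-[2,3-dimethoxy-4-(methoxymethoxy)phenyl]ethanone | CC(=O)c1ccc(OCOC)c(OC)c1OC | intermediate
5 | 1-[5-bromo-2,3-dimethoxy-4-(methoxymethoxy)phenyl]ethanone | CC(=O)c1cc(Br)c(OCOC)c(OC)c1OC | intermediate
6 | methyl 3-hydroxy-4,5-dimethoxybenzoate | COC(=O)c1cc(O)c(OC)c(OC)c1 | starting material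
7 | methyl 3,4-dimethoxy-5-(methoxymethoxy)benzoate | COCOc1cc(C(=O)OC)cc(OC)c1OC | intermediate
8 | 1-[5-bromo-2,3-dimethoxy-4-(methoxymethoxy)phenyl]-3-[3,4-dimethoxy-5-(methoxymethoxy)phenyl]propane-1,3-dione | COCOc1c(Br)cc(C(=O)CC(=O)c2cc(OC)c(OC)c(OCOC)c2)c(OC)c1OC | intermediate
9 | lithium (Z)-3-[5-bromo-2,3-dimethoxy-4-(methoxymethoxy)phenyl]-1-[3,4-dimethoxy-5-(methoxymethoxy)phenyl]-3-oxoprop-1-en-1-olate | [Li+].[O-]/C(=C\C(=O)c1cc(Br)c(OCOC)c(OC)c1OC)c1cc(OC)c(OC)c(OCOC)c1 | intermediate (not isolated)
10 | lithium (Z)-3-[5,6-didehydro-2,3-dimethoxy-4-(methoxymethoxy)phenyl]-1-[3,4-dimethoxy-5-(methoxymethoxy)phenyl]-3-oxoprop-1-en-1-olate (C8/C8a aryne) | [Li+].[O-]/C(=C\C(=O)C1=C(OC)C(OC)=C(OCOC)C#C1)c1cc(OC)c(OC)c(OCOC)c1 | intermediate (not isolated)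
11 | {2-[3,4-dimethoxy-5-(methoxymethoxy)phenyl]-5,6-dimethoxy-7-(methoxymethoxy)-4-oxo-4H-chromen-8-yl}lithium | [Li]c1c(OCOC)c(OC)c(OC)c2c(=O)cc(-c3cc(OC)c(OC)c(OCOC)c3)oc12 | intermediate (not isolated)
12 | 2-[3,4-dimethoxy-5-(methoxymethoxy)phenyl]-5,6-dimethoxy-7-(methoxymethoxy)-4H-chromen-4-one | COCOc1cc2oc(-c3cc(OC)c(OC)c(OCOC)c3)cc(=O)c2c(OC)c1OC | intermediate
13 | 7-hydroxy-2-(3-hydroxy-4,5-dimethoxyphenyl)-5,6-dimethoxy-4H-chromen-4-one | COc1cc(-c2cc(=O)c3c(OC)c(OC)c(O)cc3o2)cc(O)c1OC | target

**Total step count:** 7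
**Longest linear sequence:** 6 steps (1, 2, 3, 5, 6, 7, from gallacetophenone 1 to target 13)

**Steps most likely to fail**

1. Step 6 (bears the label "Proposed new method:"). What may go wrong: the second deprotonation may be too slow, or the aryne may be intercepted by amine or by a second enolate before the chelated enolate oxygen reaches C8a, leading to aminated or oligomeric material. The fallback uses known chemistry without an aryne, bringing in the O1–C8a oxygen as a phenol; it sets out from ester 7 and comes back at target 13. Commercial 1-(2,4-dihydroxy-6-methoxyphenyl)ethanone (CC(=O)c1c(O)cc(O)cc1OC) would be benzylated at its non-chelated hydroxyl (BnBr, K2CO3, acetone) to give 1-[4-(benzyloxy)-2-hydroxy-6-methoxyphenyl]ethanone F1. Elbs persulfate oxidation (K2S2O8, aq. NaOH) should introduce oxygen para to the free phenol as potassium 3-acetyl-6-(benzyloxy)-4-hydroxy-2-methoxyphenyl sulfate F2, which warm aq. HCl would hydrolyse to 1-[4-(benzyloxy)-3,6-dihydroxy-2-methoxyphenyl]ethanone F3. Methylation of the non-chelated hydroxyl (Me2SO4, 1 equiv, K2CO3, acetone) would give 1-[4-(benzyloxy)-6-hydroxy-2,3-dimethoxyphenyl]ethanone F4. Claisen condensation with 7 (NaH, 4 equiv, THF, reflux) should give 1-[4-(benzyloxy)-6-hydroxy-2,3-dimethoxyphenyl]-3-[3,4-dimethoxy-5-(methoxymethoxy)phenyl]propane-1,3-dione F5. HCl in MeOH at reflux should effect cyclodehydration and acetal loss to 7-(benzyloxy)-2-(3-hydroxy-4,5-dimethoxyphenyl)-5,6-dimethoxy-4H-chromen-4-one F6, and hydrogenolysis (H2, Pd/C, EtOAc) would give 13.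

2. Step 1. What may go wrong: alkylation may run on to O3 or discriminate poorly between O3 and O4, and the electron-rich triol may be oxidised by air in base. The fallback builds the same ketone from a symmetric phenol, so that adjacent hydroxyls never have to be told apart; gallacetophenone 1 is replaced, the fallback sets out from 2 and comes back at 4. Commercial 2-methoxyresorcinol (COc1c(O)cccc1O) would be C-acetylated in a Friedel–Crafts reaction (AcOH, BF3·OEt2, 90 °C; the two reactive positions are equivalent) to 1-(2,4-dihydroxy-3-methoxyphenyl)ethanone F7. Only the non-chelated para hydroxyl should then react with 2 (K2CO3, acetone) to give 1-[2-hydroxy-3-methoxy-4-(methoxymethoxy)phenyl]ethanone F8, and forcing methylation of the chelated hydroxyl (MeI, K2CO3, DMF) gives 4.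

3. Step 3. What may go wrong: bromination of the acetyl methyl group through the enol in place of the ring, or acetal loss if HBr builds up. The fallback brominates one stage earlier, where a free phenol directs; it sets out from 3 and comes back at 5. Diol 3 would be brominated para to O2–H and ortho to the acetal oxygen (NBS, DMF, −20 °C) to give 1-[5-bromo-2,3-dihydroxy-4-(methoxymethoxy)phenyl]ethanone F9, and methylation of both hydroxyls (MeI, K2CO3, DMF) gives 5.

**Further compounds**
F1 | step 6 | 1-[4-(benzyloxy)-2-hydroxy-6-methoxyphenyl]ethanone | CC(=O)c1c(O)cc(OCc2ccccc2)cc1OC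
F2 | step 6 | potassium 3-acetyl-6-(benzyloxy)-4-hydroxy-2-methoxyphenyl sulfate | CC(=O)c1c(O)cc(OCc2ccccc2)c(OS(=O)(=O)[O-])c1OC.[K+]
F3 | step 6 | 1-[4-(benzyloxy)-3,6-dihydroxy-2-methoxyphenyl]ethanone | CC(=O)c1c(O)cc(OCc2ccccc2)c(O)c1OC
F4 | step 6 | 1-[4-(benzyloxy)-6-hydroxy-2,3-dimethoxyphenyl]ethanone | CC(=O)c1c(O)cc(OCc2ccccc2)c(OC)c1OC
F5 | step 6 | 1-[4-(benzyloxy)-6-hydroxy-2,3-dimethoxyphenyl]-3-[3,4-dimethoxy-5-(methoxymethoxy)phenyl]propane-1,3-dione | COCOc1cc(C(=O)CC(=O)c2c(O)cc(OCc3ccccc3)c(OC)c2OC)cc(OC)c1OC
F6 | step 6 | 7-(benzyloxy)-2-(3-hydroxy-4,5-dimethoxyphenyl)-5,6-dimethoxy-4H-chromen-4-one | COc1cc(-c2cc(=O)c3c(OC)c(OC)c(OCc4ccccc4)cc3o2)cc(O)c1OC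
F7 | step 1 | 1-(2,4-dihydroxy-3-methoxyphenyl)ethanone | CC(=O)c1ccc(O)c(OC)c1O
F8 | step 1 | 1-[2-hydroxy-3-methoxy-4-(methoxymethoxy)phenyl]ethanone | CC(=O)c1ccc(OCOC)c(OC)c1O
F9 | step 3 | 1-[5-bromo-2,3-dihydroxy-4-(methoxymethoxy)phenyl]ethanone | CC(=O)c1cc(Br)c(OCOC)c(O)c1O
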